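**Strategy.** Everything rests on disconnecting the C12–C13 bond of ring C (C8–C9–C11–C12–C13–C14) back to a C12–C16 bond. A pinacol-derived bicyclo[3.2.1]octane-1,7-diol carries the bridgehead carbinol at C16 and an exo carbinol at C13. Its semipinacol rearrangement moves C12 from C16 to C13, so the seven-membered ring C8–C9–C11–C12–C16–C13–C14 contracts to ring C while the C16 ketone of ring D appears. The step exploits the 1,2-relationship of the ring D carbon C16 and bridgehead C13 in the C/D bicycle. Ring B comes from (R)-4-silyloxycyclopentenone, whose stereocentre relays C9 and C8; ring A and the lactone are annulated last by Michael and aldol additions.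

Key step: step 8

Remark: gibberellane numbering (C1–C19) is used for all intermediates; β is the face of ring B that carries H9 and the C15–C16 bridge in the target, α the face of the C10 lactone oxygen. Compounds 23 and 24 are expected as C4 epimer mixtures (C4 is enolised and fixed in step 15) and are written without configuration at C4. Reagents 3 and 20 are used as purchased THF solutions, and 3-bromo-2-methoxyprop-1-ene (6) is assumed to be purchasable.

Step 1
Reactants: 1 (R)-4-(tert-butyldimethylsilyloxy)cyclopent-2-en-1-one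
Product: 2 (R)-4-(tert-butyldimethylsilyloxy)-2-iodocyclopent-2-en-1-one
Conditions: I2, pyridine, CH2Cl2, 0 °C → rt
Reagents that add atoms: iodine, II
Why: α-iodination of the enone by pyridine conjugate addition, iodination of the enolate and elimination should give the 2-iodoenone without touching the C10 stereocentre.

Step 2
Reactants: 2 (R)-4-(tert-butyldimethylsilyloxy)-2-iodocyclopent-2-en-1-one; 3 (1,3-dioxolan-2-ylmethyl)zinc bromide
Product: 4 (R)-4-(tert-butyldimethylsilyloxy)-2-(1,3-dioxolan-2-ylmethyl)cyclopent-2-en-1-one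
Conditions: Pd2(dba)3 (2.5 mol %), P(2-furyl)3 (10 mol %), THF/DMF, rt
Reagents that add atoms: none
Why: Negishi coupling of the α-iodoenone with the sp3 zinc reagent should place the masked CH2CHO arm (C14, C13) on C8.

Step 3
Reactants: 4 (R)-4-(tert-butyldimethylsilyloxy)-2-(1,3-dioxolan-2-ylmethyl)cyclopent-2-en-1-one; 5 allylmagnesium bromide; 6 3-bromo-2-methoxyprop-1-ene
Product: 9 9α-allyl-10β-(tert-butyldimethylsilyloxy)-8α-(1,3-dioxolan-2-ylmethyl)-8β-(2-methoxyprop-2-enyl)cyclopentan-6-one, via trimethylsilyl enol ether 7 (not isolated), via lithium enolate 8 (not isolated)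
Conditions: CuBr·SMe2 (10 mol %), Me3SiCl, THF, −78 °C; volatiles removed; MeLi, THF, 0 °C; then 6, DMPU, −78 → −20 °C
Reagents that add atoms: none
Why: Copper-catalysed, silyl-assisted conjugate allylation anti to the C10 silyloxy group should set C9 (allyl α, H β), and alkylation of the regiodefined lithium enolate anti to the new C9 allyl group should set the C8 quaternary centre with the C15–C16 arm β and the acetal arm α.

Step 4
Reactants: 9 9α-allyl-10β-(tert-butyldimethylsilyloxy)-8α-(1,3-dioxolan-2-ylmethyl)-8β-(2-methoxyprop-2-enyl)cyclopentan-6-one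
Product: 10 C5=C6 enol triflate of ketone 9
Conditions: KN(SiMe3)2, PhNTf2, THF, −78 °C
Reagents that add atoms: N-phenylbis(trifluoromethanesulfonimide), O=S(=O)(N(c1ccccc1)S(=O)(=O)C(F)(F)F)C(F)(F)F
Why: Kinetic deprotonation at C5 (the only enolisable position) with O-sulfonylation at −78 °C should outrun β-elimination of the C10 silyloxy group and store C6 as an enol triflate for later carbonylation.

Step 5
Reactants: 10 C5=C6 enol triflate of ketone 9
Product: 11 trans-fused bicyclic methyl enol ether (six-membered ring C8–C15–C16(OMe)=C12–C11–C9 on ring B)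
Conditions: second-generation Grubbs catalyst (5 mol %), toluene, 60 °C
Reagents that add atoms: none
Why: Ring-closing metathesis between the monosubstituted allyl alkene and the 1,1-disubstituted enol ether should close the six-membered ring, whose trans fusion was fixed in step 3.

Step 6
Reactants: 11 trans-fused bicyclic methyl enol ether
Product: 12 keto aldehyde (C16 ketone in the six-membered ring; 8α-CH2CHO; 10β-OTBS; C6 enol triflate)
Conditions: PPTS (20 mol %), acetone/H2O (4:1), 55 °C
Reagents that add atoms: water, O
Why: Buffered acid hydrolysis should cleave the enol ether and the dioxolane, while the secondary silyl ether, which stronger aqueous acid would remove, and the enol triflate survive.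

Step 7
Reactants: 12 keto aldehyde
Product: 13 tricyclic diol (bicyclo[3.2.1]octane with bridgeheads C8 and C16; bridgehead 16-OH; exo 13-OH syn to the one-carbon bridge C15)
Conditions: SmI2 (2.5 equiv), MeOH (2 equiv), THF, −78 → 0 °C
Reagents that add atoms: none
Why: Intramolecular pinacol coupling of the aldehyde ketyl with the C16 ketone (the axial CH2CHO arm on C8 can only reach C16) should give the samarium-bridged cis-diol, which places the C13 hydroxyl on the less hindered exo side; C16 is fixed by the bicycle.

Step 8
Reactants: 13 tricyclic diol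
Product: 15 rearranged C16 ketone (bicyclo[3.2.1]octane with bridgeheads C8 and C13; ring C C8–C9–C11–C12–C13–C14), via C13 mesylate 14 (not isolated)
Conditions: MsCl, Et3N, CH2Cl2, −20 °C; then KOtBu, THF, −20 → 0 °C
Reagents that add atoms: none
Why: The secondary C13 hydroxyl is mesylated selectively (the bridgehead C16 hydroxyl is tertiary and inert), then the C16 alkoxide pushes the C16–C12 bond onto C13 with loss of mesylate and C16 becomes the ketone. This is a semipinacol rearrangement of a vicinal diol monosulfonate, the Wagner–Meerwein shift that interconverts the two bicyclo[3.2.1]octane skeletons. No ring is closed by a cyclisation: the suprafacial 1,2-shift contracts the seven-membered ring C8–C9–C11–C12–C16–C13–C14 to the six-membered ring C and at the same time expands the six-membered ring C8–C9–C11–C12–C16–C15 to the seven-membered ring that holds C15 and C16. The new stereocentre C13 is formed with inversion at the carbon that loses mesylate and has the only configuration the bridged framework allows once C8 is fixed. The step needs migration of C12 and not of C15: the exo mesylate from step 7 is antiperiplanar to C16–C12 and roughly orthogonal to C16–C15, a shift of C15 would build a cyclobutane, and formation of the carbonyl group should make the shift irreversible.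

Step 9
Reactants: 15 rearranged C16 ketone
Product: 16 exocyclic methylene compound (C16=C17; 10β-OTBS; C6 enol triflate)
Conditions: Ph3PCH3Br, KOtBu, THF, 0 °C → rt
Reagents that add atoms: methyltriphenylphosphonium bromide, [Br-].C[P+](c1ccccc1)(c1ccccc1)c1ccccc1
Why: Wittig methylenation of the unhindered C16 ketone should install C17 while the enol triflate and silyl ether stay intact.

Step 10
Reactants: 16 exocyclic methylene enol triflate
Product: 17 benzyl ester (C7) conjugated with C5=C6
Conditions: Pd(OAc)2 (5 mol %), dppf (10 mol %), CO (1 atm), BnOH, Et3N, DMF, 60 °C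
Reagents that add atoms: carbon monoxide, [C-]#[O+]; benzyl alcohol, OCc1ccccc1
Why: Palladium-catalysed alkoxycarbonylation of the enol triflate (oxidative addition, CO insertion, alcoholysis) should introduce C7 as the benzyl ester.

Step 11
Reactants: 17 benzyl ester with 10β-OTBS
Product: 18 10β-alcohol
Conditions: HF·pyridine, THF, 0 °C → rt
Reagents that add atoms: none
Why: Fluoride-driven Si–O cleavage under buffered, non-basic conditions should free the allylic alcohol without isomerising the γ-oxygenated enoate.

Step 12
Reactants: 18 10β-alcohol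
Product: 19 tricyclic enone (C10 ketone; C5=C6–CO2Bn; 16-methylene)
Conditions: Dess–Martin periodinane, CH2Cl2, 0 °C → rt
Reagents that add atoms: none
Why: Dess–Martin oxidation of the allylic alcohol should give the enone, in which C9 (now α to the ketone) already has the thermodynamically preferred cis B/C fusion.

Step 13
Reactants: 19 tricyclic enone; 20 [2-(1,3-dioxan-2-yl)ethyl]magnesium bromide
Product: 22 10α-propanoate with 10β-[2-(1,3-dioxan-2-yl)ethyl] chain (C1–C3), via bromomagnesium alkoxide 21 (not isolated)
Conditions: LaCl3·2LiCl (30 mol %), THF, −78 °C; then (EtCO)2O, DMAP (cat.), −78 °C → rt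
Reagents that add atoms: propionic anhydride, CCC(=O)OC(=O)CC
Why: Lanthanum-assisted 1,2-addition of the Grignard reagent to the C10 ketone should occur on the β face, anti to the adjacent C9–C11 bond (1,2-induction), leaving the oxygen α, and the tertiary magnesium alkoxide is acylated in the same flask.

Step 14
Reactants: 22 10α-propanoate
Product: 23 19,10-lactone (C4–C5 bond formed; H5 β; 6β-CO2Bn; C4 epimers)
Conditions: KN(SiMe3)2, THF/DMF, −78 → −40 °C; AcOH quench
Reagents that add atoms: none
Why: Intramolecular Michael addition of the propanoate enolate (C4) to C5 of the enoate, which has no γ-hydrogen to compete for the base, should give the γ-lactone, cis-fused because the tether runs through the α oxygen on C10 (H5 β), with C6 protonated to the more stable β-ester trans to C4.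

Step 15
Reactants: 23 19,10-lactone with acetal side chain
Product: 25 benzyl ester of the ring A hydroxy lactone bearing the 16-methylene group, via aldehyde 24 (not isolated)
Conditions: AcOH/H2O (4:1), 50 °C; concentrate; then KOtBu (20 mol %), 18-crown-6, THF, −78 → −40 °C; AcOH quench
Reagents that add atoms: water, O
Why: After acetal hydrolysis, a 6-(enolexo)-exo-trig aldol addition of the lactone enolate C4 to the C3 aldehyde should close ring A; C4 is fixed by the bridged lactone geometry, and a kinetic open transition state with the aldehyde C=O anti to the lactone carbonyl should give the axial 3β-alcohol.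

Step 16
Reactants: 25 benzyl ester of the ring A hydroxy lactone bearing the 16-methylene group
Product: 26 benzyl ester of the target (tertiary 16-hydroxyl and 16-methyl in place)
Conditions: Co(acac)2 (20 mol %), PhSiH3, O2 (1 atm), THF/iPrOH, rt
Reagents that add atoms: dioxygen, O=O
Why: Mukaiyama hydration should transfer a hydrogen atom to C17 and trap the tertiary C16 radical with oxygen on the exo face (the side of C14, away from C11 and C12), giving the Markovnikov alcohol with exo 16-OH and endo methyl.

Step 17
Reactants: 26 benzyl ester of the target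
Product: 27 target gibberellin (free 7-carboxylic acid)
Conditions: H2 (1 atm), Pd/C, EtOAc, rt
Reagents that add atoms: none
Why: Hydrogenolysis of the benzyl ester under neutral conditions should free the C7 acid without risk to the 3β-hydroxy lactone, as no other reducible group remains.

**Compound list**

1 | (R)-4-(tert-butyldimethylsilyloxy)cyclopent-2-en-1-one | O=C1C=C[C@H](O[Si](C)(C)C(C)(C)C)C1 | starting material
2 | (R)-4-(tert-butyldimethylsilyloxy)-2-iodocyclopent-2-en-1-one | O=C1C(I)=C[C@H](O[Si](C)(C)C(C)(C)C)C1 | intermediate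
3 | (1,3-dioxolan-2-ylmethyl)zinc bromide | Br[Zn]CC1OCCO1 | starting material
4 | (R)-4-(tert-butyldimethylsilyloxy)-2-(1,3-dioxolan-2-ylmethyl)cyclopent-2-en-1-one | O=C1C(CC2OCCO2)=C[C@H](O[Si](C)(C)C(C)(C)C)C1 | intermediate
5 | allylmagnesium bromide | C=CC[Mg]Br | starting material
6 | 3-bromo-2-methoxyprop-1-ene | C=C(OC)CBr | starting material
7 | trimethylsilyl enol ether (C6–OSiMe3, C6=C8) with 9α-allyl and 10β-OTBS | C[Si](C)(C)OC1=C(CC2OCCO2)[C@@H](CC=C)[C@H](O[Si](C)(C)C(C)(C)C)C1 | intermediate
8 | lithium enolate corresponding to 7 | [Li]OC1=C(CC2OCCO2)[C@@H](CC=C)[C@H](O[Si](C)(C)C(C)(C)C)C1 | intermediate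
9 | 9α-allyl-10β-(tert-butyldimethylsilyloxy)-8α-(1,3-dioxolan-2-ylmethyl)-8β-(2-methoxyprop-2-enyl)cyclopentan-6-one | O=C1[C@](CC2OCCO2)(CC(=C)OC)[C@@H](CC=C)[C@H](O[Si](C)(C)C(C)(C)C)C1 | intermediate
10 | C5=C6 enol triflate of 9 | FC(F)(F)S(=O)(=O)OC1=C[C@@H](O[Si](C)(C)C(C)(C)C)[C@H](CC=C)[C@@]1(CC2OCCO2)CC(=C)OC | intermediate
11 | trans-fused bicyclic methyl enol ether (ring C8–C15–C16(OMe)=C12–C11–C9) | FC(F)(F)S(=O)(=O)OC1=C[C@@H](O[Si](C)(C)C(C)(C)C)[C@@H]2CC=C(OC)C[C@@]12CC3OCCO3 | intermediate
12 | keto aldehyde (16-ketone, 8α-CH2CHO) | FC(F)(F)S(=O)(=O)OC1=C[C@@H](O[Si](C)(C)C(C)(C)C)[C@@H]2CCC(=O)C[C@@]12CC=O | intermediate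
13 | tricyclic diol (bridgehead 16-OH, exo 13-OH) | FC(F)(F)S(=O)(=O)OC1=C[C@@H](O[Si](C)(C)C(C)(C)C)[C@@H]2CC[C@@]3(O)C[C@@]12C[C@@H]3O | intermediate
14 | C13 mesylate of diol 13 | FC(F)(F)S(=O)(=O)OC1=C[C@@H](O[Si](C)(C)C(C)(C)C)[C@@H]2CC[C@@]3(O)C[C@@]12C[C@@H]3OS(C)(=O)=O | intermediate
15 | rearranged C16 ketone (bridgeheads C8 and C13) | FC(F)(F)S(=O)(=O)OC1=C[C@@H](O[Si](C)(C)C(C)(C)C)[C@@H]2CC[C@@H]3C[C@]12CC3=O | intermediate
16 | exocyclic methylene enol triflate (C16=C17) | FC(F)(F)S(=O)(=O)OC1=C[C@@H](O[Si](C)(C)C(C)(C)C)[C@@H]2CC[C@@H]3C[C@]12CC3=C | intermediate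
17 | benzyl C7 ester with 10β-OTBS | O=C(OCc1ccccc1)C1=C[C@@H](O[Si](C)(C)C(C)(C)C)[C@@H]2CC[C@@H]3C[C@]12CC3=C | intermediate
18 | 10β-alcohol | O=C(OCc1ccccc1)C1=C[C@@H](O)[C@@H]2CC[C@@H]3C[C@]12CC3=C | intermediate
19 | tricyclic enone (C10 ketone, C5=C6–CO2Bn, 16-methylene) | O=C(OCc1ccccc1)C1=CC(=O)[C@@H]2CC[C@@H]3C[C@]12CC3=C | intermediate
20 | [2-(1,3-dioxan-2-yl)ethyl]magnesium bromide | Br[Mg]CCC1OCCCO1 | starting material
21 | bromomagnesium 10α-alkoxide | O=C(OCc1ccccc1)C1=C[C@@](O[Mg]Br)(CCC2OCCCO2)[C@@H]2CC[C@@H]3C[C@]12CC3=C | intermediate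
22 | 10α-propanoate with 10β-[2-(1,3-dioxan-2-yl)ethyl] chain | O=C(OCc1ccccc1)C1=C[C@@](OC(=O)CC)(CCC2OCCCO2)[C@@H]2CC[C@@H]3C[C@]12CC3=C | intermediate
23 | 19,10-lactone with acetal side chain (C4 epimers) | CC1C(=O)O[C@]2(CCC3OCCCO3)[C@@H]3CC[C@@H]4C[C@]3(CC4=C)[C@@H](C(=O)OCc3ccccc3)[C@@H]21 | intermediate
24 | 19,10-lactone C3 aldehyde (C4 epimers) | CC1C(=O)O[C@]2(CCC=O)[C@@H]3CC[C@@H]4C[C@]3(CC4=C)[C@@H](C(=O)OCc3ccccc3)[C@@H]21 | intermediate
25 | benzyl ester of the ring A hydroxy lactone bearing the 16-methylene group (3β-OH; 19,10-lactone; C16=C17) | C[C@@]12C(=O)O[C@]3(CC[C@@H]1O)[C@@H]1CC[C@@H]4C[C@]1(CC4=C)[C@@H](C(=O)OCc1ccccc1)[C@@H]32 | intermediate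
26 | benzyl ester of the target (3β,16-dihydroxy-16-methyl; 19,10-lactone) | C[C@@]12C(=O)O[C@]3(CC[C@@H]1O)[C@@H]1CC[C@@H]4C[C@]1(C[C@@]4(C)O)[C@@H](C(=O)OCc1ccccc1)[C@@H]32 | intermediate
27 | target gibberellin (3β,16-dihydroxy-16-methyl 19,10-lactone 7-carboxylic acid) | C[C@@]12C(=O)O[C@]3(CC[C@@H]1O)[C@@H]1CC[C@@H]4C[C@]1(C[C@@]4(C)O)[C@@H](C(=O)O)[C@@H]32 | target

**Total step count:** 17. **Longest linear sequence:** 17 steps (1 → 27).

**Steps most likely to fail**

Step 3. The hindered, tetrasubstituted enolate may be O-alkylated or may react too slowly with the labile 2-methoxyallyl bromide, so the quaternary centre at C8 is not built cleanly. The fallback sets out from lithium enolate 8 and returns at 10. Enolate 8 is alkylated with methyl bromoacetate (THF/DMPU, −78 → −20 °C), which should give the keto ester F1 with the same anti selectivity. KN(SiMe3)2 and PhNTf2 at −78 °C then convert the ketone into the enol triflate ester F2. Methylenation of the ester carbonyl with Cp2TiMe2 (toluene, 65 °C) turns CH2CO2Me into the CH2C(OMe)=CH2 enol ether, which is compound 10.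

Step 14. The 5-(enolendo)-exo-trig closure is stereoelectronically strained, so proton transfer or intermolecular Claisen condensation of the ester enolate may outrun C4–C5 bond formation. The fallback sets out from 19 and returns at 23. Reagent 20 is added as in step 13 but the alkoxide is quenched with water to give the tertiary alcohol F3. Acylation with 2-bromopropanoyl bromide (pyridine, DMAP, CH2Cl2) gives the 2-bromopropanoate F4. Bu3SnH with AIBN in benzene at 80 °C under slow addition should then close the lactone by 5-exo radical cyclisation of the α-ester radical onto C5, and hydrogen transfer to the ester-stabilised C6 radical gives 23.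

Step 15. Facial selectivity at C3 may be poor, or retro-aldol equilibration may drift toward the equatorial 3α-alcohol.

Further compounds
F1 | step 3 | 9α-allyl-10β-(tert-butyldimethylsilyloxy)-8α-(1,3-dioxolan-2-ylmethyl)-8β-(methoxycarbonylmethyl)cyclopentan-6-one | O=C1[C@](CC2OCCO2)(CC(=O)OC)[C@@H](CC=C)[C@H](O[Si](C)(C)C(C)(C)C)C1
F2 | step 3 | C5=C6 enol triflate of the keto ester | FC(F)(F)S(=O)(=O)OC1=C[C@@H](O[Si](C)(C)C(C)(C)C)[C@H](CC=C)[C@@]1(CC2OCCO2)CC(=O)OC
F3 | step 14 | tertiary 10α-alcohol with 10β-[2-(1,3-dioxan-2-yl)ethyl] chain | O=C(OCc1ccccc1)C1=C[C@@](O)(CCC2OCCCO2)[C@@H]2CC[C@@H]3C[C@]12CC3=C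
F4 | step 14 | 10α-(2-bromopropanoate) of the tertiary alcohol | O=C(OCc1ccccc1)C1=C[C@@](OC(=O)C(C)Br)(CCC2OCCCO2)[C@@H]2CC[C@@H]3C[C@]12CC3=C
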